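## Retrosynthetic overview

1. Quinone ring numbering: C1 (C=O next to the ring CH), C2 and C3 (the two C–OMe), C4 (second C=O), C5 (carries chroman C3), C6 (CH). Target 20 ⇐ Teuber oxidation at C4 of phenol 19 ⇐ removal of a marker ester on C6 and O-methylation at C3 of resorcylate 16 ⇐ aromatization of keto ester 14.
2. Key disconnections in 14: C5–C6 (Michael addition of dimethyl malonate 12 to enone 11), then ring closure C1–C2 by intramolecular Claisen condensation (C2 = methoxy-bearing α'-carbon of the ketone, C1 = a malonate ester carbon), both in one pot.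
3. Enabling feature: the contiguous O–C1, MeO–C2, O–C3 triad with C5 meta to C1 and C3 makes the quinone ring a masked 2-methoxycyclohexane-1,3-dione whose C5 is the β-carbon of an enone. The unused malonate ester stays on C6 and, by hydrogen bonding to the C1 hydroxyl, keeps the C1 and C3 oxygens distinguishable.
4. Enone 11 ⇐ in situ oxidation/Wittig olefination of alcohol 5 with ylide 9 ⇐ Ir-catalysed asymmetric hydrogenation of chromene allylic alcohol 4 (sets chroman C3) ⇐ chromene aldehyde 3 from salicylaldehyde 1 and acrolein 2.
5. Ring order: pyran ring of the chroman first (step 1), then the carbocycle that becomes the quinone (step 6).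

Key step: step 6

Remarks. R* = (3S)-6,7-dimethoxy-3,4-dihydro-2H-chromen-3-yl, bonded through chroman C3. In the Why lines C1–C6 are the quinone-ring atoms as numbered above, and chroman atoms are always called "chroman C3" and so on.
In step 3 the ligand enantiomer that furnishes the (S)-alcohol 5 is the one used; the sense of induction is to be confirmed on the first run.

## Route

Step 1
Reactants: 1 2-hydroxy-4,5-dimethoxybenzaldehyde; 2 acrolein
Product: 3 6,7-dimethoxy-2H-chromene-3-carbaldehyde
Conditions: K2CO3, 1,4-dioxane, reflux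
Reagents that add atoms: none
Why: Domino oxa-Michael addition/intramolecular aldol condensation of a salicylaldehyde with acrolein is the standard route to 2H-chromene-3-carbaldehydes and builds the pyran ring with the one-carbon handle on chroman C3.

Step 2
Reactants: 3 6,7-dimethoxy-2H-chromene-3-carbaldehyde
Product: 4 (6,7-dimethoxy-2H-chromen-3-yl)methanol
Conditions: NaBH4, CeCl3·7H2O, MeOH, 0 °C
Reagents that add atoms: none
Why: Luche reduction gives selective 1,2-reduction of the enal to the allylic alcohol needed as the hydrogenation substrate.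

Step 3
Reactants: 4 (6,7-dimethoxy-2H-chromen-3-yl)methanol
Product: 5 R*-methanol, [(3S)-6,7-dimethoxy-3,4-dihydro-2H-chromen-3-yl]methanol
Conditions: H2 (50 bar), [Ir(cod)(tBu-PHOX)]BArF (1 mol%, whichever enantiomer gives (S)-5; tBu-PHOX = 4-tert-butyl-2-[2-(diphenylphosphanyl)phenyl]-4,5-dihydrooxazole, BArF = tetrakis[3,5-bis(trifluoromethyl)phenyl]borate), CH2Cl2, rt
Reagents that add atoms: none
Why: Iridium-catalysed asymmetric hydrogenation with a chiral phosphinooxazoline ligand is the standard method for trisubstituted, aryl-conjugated allylic alcohols of the (E)-2-alkyl-3-arylprop-2-en-1-ol type, to which 4 belongs, and the catalyst delivers H2 to one face of the chromene C3=C4 bond, which sets chroman C3 as the only stereocentre of the route.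

Step 4
Reactants: 6 methyltriphenylphosphonium bromide (2 equiv); 7 methyl methoxyacetate
Product: 9 1-methoxy-3-(triphenyl-λ5-phosphanylidene)propan-2-one, via methylenetriphenylphosphorane 8 (not isolated)
Conditions: n-BuLi (2 equiv), THF, 0 °C; then 7, 0 °C → rt
Reagents that add atoms: none
Why: Acylation of methylenetriphenylphosphorane by an ester, followed by deprotonation of the resulting β-keto phosphonium ion by the second equivalent of ylide (transylidation), is the usual preparation of acyl-stabilized Wittig reagents.

Step 5
Reactants: 5 R*-methanol; 9 1-methoxy-3-(triphenyl-λ5-phosphanylidene)propan-2-one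
Product: 11 (3E)-1-methoxy-4-R*-but-3-en-2-one, via chroman-3-carbaldehyde 10 (not isolated)
Conditions: Dess–Martin periodinane (1.3 equiv), 9 (2.5 equiv) present from the start, CH2Cl2, 0 °C → 35 °C
Reagents that add atoms: none
Why: Dess–Martin oxidation in the presence of the stabilized ylide lets the aldehyde undergo E-selective Wittig olefination as soon as it forms, so the enolizable β-aryloxy aldehyde is never isolated or exposed to strong base and chroman C3 keeps its configuration (its descriptor is R in 10 and S in 11 only because of ligand priorities).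

Step 6
Reactants: 11 (3E)-1-methoxy-4-R*-but-3-en-2-one; 12 dimethyl malonate
Product: 14 methyl 3-methoxy-2,4-dioxo-6-R*-cyclohexane-1-carboxylate (enol tautomers; mixture of ring diastereomers), via Michael adduct 13 (not isolated)
Conditions: NaOMe (1.2 equiv), 12 (1.2 equiv), MeOH, 0 °C → rt; then reflux; aq. HCl, 0 °C
Reagents that add atoms: none
Why: Sodiomalonate adds to the β-carbon C5 of the (E)-enone (Michael addition, C5–C6 bond) and, on heating, the α'-enolate of the methoxymethyl ketone (C2) attacks one ester carbonyl of the malonate unit (C1) in an intramolecular Claisen (Dieckmann-type) condensation that closes the six-membered carbocycle through the C1–C2 bond. The closest known reaction type is the enone–malonate annulation that gives dimedone and the methyl 2,4-dioxocyclohexanecarboxylate precursors of olivetol. Ring closure is a 6-exo-trig acyl substitution; C-acylation from the other α-carbon (C4) would need a four-membered ring, O-acylation is reversible under methoxide, and loss of methoxide followed by deprotonation to the tricarbonyl enolate makes the carbocycle the thermodynamic sink. New centres arise at C5, C6 and C2 without control, which does not matter because all three become sp2 in step 7, and the one stereocentre that must survive, chroman C3, takes no part. The selectivity needed is that conjugate addition outruns γ-deprotonation of the enone at chroman C3: the base present during the addition is the malonate anion, far too weak to remove that proton, and after the addition chroman C3 is no longer next to a π-acceptor. Because the unreacted ester stays on C6 next to the new C1 carbonyl, the product is unsymmetrical and C1 and C3 remain distinguishable in the later methylation.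

Step 7
Reactants: 14 methyl 3-methoxy-2,4-dioxo-6-R*-cyclohexane-1-carboxylate
Product: 16 methyl 2,4-dihydroxy-3-methoxy-6-R*-benzoate, via bromo tricarbonyl compound 15 (not isolated)
Conditions: Br2 (1.0 equiv), DMF, 0 °C; then 80 °C
Reagents that add atoms: none
Why: Halogenation–dehydrohalogenation aromatization: bromine should attack the enolized tricarbonyl unit far faster than the aryl ethers, and thermal loss of HBr from the bromo compound (directly or after bromine shift to C6, in either case through the β-keto ester enol) gives a dienone that tautomerizes to the resorcylate, as in the standard conversion of enone–malonate adducts into 2,4-dihydroxybenzoates; C5 becomes sp2 and the ester stays on C6.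

Step 8
Reactants: 16 methyl 2,4-dihydroxy-3-methoxy-6-R*-benzoate
Product: 17 methyl 2-hydroxy-3,4-dimethoxy-6-R*-benzoate
Conditions: MeI (1.1 equiv), K2CO3 (1.1 equiv), acetone, rt
Reagents that add atoms: iodomethane, CI
Why: Williamson methylation: in a 2,4-dihydroxybenzoate the hydroxyl ortho to the ester (on C1) is held in an intramolecular hydrogen bond and is much less nucleophilic, so one equivalent of MeI with K2CO3 should methylate only the para hydroxyl (on C3).

Step 9
Reactants: 17 methyl 2-hydroxy-3,4-dimethoxy-6-R*-benzoate
Product: 19 2,3-dimethoxy-5-R*-phenol, via salicylic acid 18 (not isolated)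
Conditions: KOH, DMSO/H2O, 110 °C; then aq. HCl to pH 1, 100 °C
Reagents that add atoms: none
Why: Saponification followed by acid-promoted protodecarboxylation, which is easy for a salicylic acid whose ipso carbon is ortho to OH and para to OMe, removes the marker ester and leaves H on C6; no acidic site is near chroman C3.

Step 10
Reactants: 19 2,3-dimethoxy-5-R*-phenol
Product: 20 2,3-dimethoxy-5-R*-cyclohexa-2,5-diene-1,4-dione
Conditions: ON(SO3K)2 (2.5 equiv), KH2PO4 buffer (pH 6), acetone/H2O, 0 °C → rt
Reagents that add atoms: potassium nitrosodisulfonate (Fremy's salt), [K+].[K+].[O]N(S(=O)(=O)[O-])S(=O)(=O)[O-]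
Why: Teuber oxidation: Fremy's salt converts a phenol with a free para position into the para-quinone through the phenoxyl radical, here placing the second carbonyl on C4, does not touch aryl ethers, and the buffered medium avoids base-induced epimerization of the now quinone-activated chroman C3.

## Compound list

1 | 2-hydroxy-4,5-dimethoxybenzaldehyde | O=Cc1cc(OC)c(OC)cc1O | starting material
2 | acrolein (prop-2-enal) | C=CC=O | starting material
3 | 6,7-dimethoxy-2H-chromene-3-carbaldehyde | O=CC1=Cc2cc(OC)c(OC)cc2OC1 | intermediate
4 | (6,7-dimethoxy-2H-chromen-3-yl)methanol | OCC1=Cc2cc(OC)c(OC)cc2OC1 | intermediate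
5 | [(3S)-6,7-dimethoxy-3,4-dihydro-2H-chromen-3-yl]methanol | OC[C@H]1COc2cc(OC)c(OC)cc2C1 | intermediate
6 | methyltriphenylphosphonium bromide | C[P+](c1ccccc1)(c1ccccc1)c1ccccc1.[Br-] | starting material
7 | methyl methoxyacetate | COCC(=O)OC | starting material
8 | methylenetriphenylphosphorane | C=P(c1ccccc1)(c1ccccc1)c1ccccc1 | intermediate
9 | 1-methoxy-3-(triphenyl-λ5-phosphanylidene)propan-2-one | COCC(=O)C=P(c1ccccc1)(c1ccccc1)c1ccccc1 | intermediate
10 | (3R)-6,7-dimethoxy-3,4-dihydro-2H-chromene-3-carbaldehyde | O=C[C@H]1COc2cc(OC)c(OC)cc2C1 | intermediate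
11 | (3E)-4-[(3S)-6,7-dimethoxy-3,4-dihydro-2H-chromen-3-yl]-1-methoxybut-3-en-2-one | COCC(=O)/C=C/[C@H]1COc2cc(OC)c(OC)cc2C1 | intermediate
12 | dimethyl malonate | COC(=O)CC(=O)OC | starting material
13 | dimethyl 2-{1-[(3S)-6,7-dimethoxy-3,4-dihydro-2H-chromen-3-yl]-4-methoxy-3-oxobutyl}propanedioate (both epimers at the new centre) | COCC(=O)CC(C(C(=O)OC)C(=O)OC)[C@H]1COc2cc(OC)c(OC)cc2C1 | intermediate
14 | methyl 6-[(3S)-6,7-dimethoxy-3,4-dihydro-2H-chromen-3-yl]-3-methoxy-2,4-dioxocyclohexane-1-carboxylate (ring centres unassigned) | COC(=O)C1C(=O)C(OC)C(=O)CC1[C@H]1COc2cc(OC)c(OC)cc2C1 | intermediate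
15 | methyl 3-bromo-6-[(3S)-6,7-dimethoxy-3,4-dihydro-2H-chromen-3-yl]-3-methoxy-2,4-dioxocyclohexane-1-carboxylate | COC(=O)C1C(=O)C(Br)(OC)C(=O)CC1[C@H]1COc2cc(OC)c(OC)cc2C1 | intermediate
16 | methyl 6-[(3S)-6,7-dimethoxy-3,4-dihydro-2H-chromen-3-yl]-2,4-dihydroxy-3-methoxybenzoate | COC(=O)c1c(O)c(OC)c(O)cc1[C@H]1COc2cc(OC)c(OC)cc2C1 | intermediate
17 | methyl 6-[(3S)-6,7-dimethoxy-3,4-dihydro-2H-chromen-3-yl]-2-hydroxy-3,4-dimethoxybenzoate | COC(=O)c1c(O)c(OC)c(OC)cc1[C@H]1COc2cc(OC)c(OC)cc2C1 | intermediate
18 | 6-[(3S)-6,7-dimethoxy-3,4-dihydro-2H-chromen-3-yl]-2-hydroxy-3,4-dimethoxybenzoic acid | OC(=O)c1c(O)c(OC)c(OC)cc1[C@H]1COc2cc(OC)c(OC)cc2C1 | intermediate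
19 | 5-[(3S)-6,7-dimethoxy-3,4-dihydro-2H-chromen-3-yl]-2,3-dimethoxyphenol | Oc1cc(cc(OC)c1OC)[C@H]1COc2cc(OC)c(OC)cc2C1 | intermediate
20 | 5-[(3S)-6,7-dimethoxy-3,4-dihydro-2H-chromen-3-yl]-2,3-dimethoxycyclohexa-2,5-diene-1,4-dione | COC1=C(OC)C(=O)C([C@H]2COc3cc(OC)c(OC)cc3C2)=CC1=O | target

## Step count and risks

Total steps: 10. Longest linear sequence: 9 steps (steps 1–3 and 5–10); step 4 is a one-step side branch.

Three steps most likely to fail:

**Step 7.** Electrophilic bromination of the electron-rich dimethoxychroman ring may compete with attack on the enol, or the brominated tricarbonyl intermediate may lose its C2 methoxy group instead of eliminating HBr cleanly. The fallback avoids halogen altogether. Setting out from 14, double O-silylation (Me3SiOTf, Et3N, CH2Cl2, 0 °C) would give the cyclohexa-1,3-diene methyl 6-R*-3-methoxy-2,4-bis(trimethylsilyloxy)cyclohexa-1,3-diene-1-carboxylate F1. Dehydrogenation of this diene with DDQ (toluene, 0 °C), which should be far faster than benzylic oxidation of the chroman, would give the aromatic bis-silyl ether methyl 6-R*-3-methoxy-2,4-bis(trimethylsilyloxy)benzoate F2. K2CO3 in MeOH would remove both silyl groups, and the route is rejoined at 16.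

**Step 10.** Radical coupling at the doubly flanked para carbon C4 may be slow, so that attack at C6 (ortho-quinone formation) or over-oxidation of the product competes. The fallback is the azo-coupling route to quinones. Setting out from 19, coupling with diazotized 4-aminobenzenesulfonic acid (aq. NaOH, 0 °C) para to the hydroxyl would give the azo phenol 4-[(E)-(4-hydroxy-2,3-dimethoxy-6-R*-phenyl)diazenyl]benzenesulfonic acid F3. Reductive cleavage with Na2S2O4 (aq. NaOH, 50 °C) would give the aminophenol 4-amino-2,3-dimethoxy-5-R*-phenol F4. Oxidation with FeCl3 in aq. HCl and hydrolysis of the quinone imine would return to the route at 20.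

**Step 5.** Configuration at chroman C3 may erode while the β-aryloxy aldehyde 10 is present (enolization, or retro-oxa-Michael ring opening and re-closure), especially if the ketone-stabilized ylide reacts slowly. The fallback never makes the aldehyde. Setting out from 5, iodination (I2, PPh3, imidazole, CH2Cl2) would give (3R)-3-(iodomethyl)-6,7-dimethoxy-3,4-dihydro-2H-chromene F5. Separately, acylation of lithiated methyl phenyl sulfoxide (LiN(iPr)2, THF, −78 °C) with 7 would give the β-keto sulfoxide 1-methoxy-3-(phenylsulfinyl)propan-2-one F6. C-alkylation of its sodium salt (NaH, DMF, 50 °C) with F5 would give 1-methoxy-3-(phenylsulfinyl)-4-R*-butan-2-one F7. Thermal syn-elimination of the sulfoxide (toluene, CaCO3, 110 °C) would then form the (E)-enone and rejoin the route at 11.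

Further compounds
F1 | step 7 | methyl 6-[(3S)-6,7-dimethoxy-3,4-dihydro-2H-chromen-3-yl]-3-methoxy-2,4-bis[(trimethylsilyl)oxy]cyclohexa-1,3-diene-1-carboxylate | COC(=O)C1=C(O[Si](C)(C)C)C(OC)=C(O[Si](C)(C)C)CC1[C@H]1COc2cc(OC)c(OC)cc2C1
F2 | step 7 | methyl 6-[(3S)-6,7-dimethoxy-3,4-dihydro-2H-chromen-3-yl]-3-methoxy-2,4-bis[(trimethylsilyl)oxy]benzoate | COC(=O)c1c(O[Si](C)(C)C)c(OC)c(O[Si](C)(C)C)cc1[C@H]1COc2cc(OC)c(OC)cc2C1
F3 | step 10 | 4-[(E)-{6-[(3S)-6,7-dimethoxy-3,4-dihydro-2H-chromen-3-yl]-4-hydroxy-2,3-dimethoxyphenyl}diazenyl]benzenesulfonic acid | OS(=O)(=O)c1ccc(cc1)/N=N/c1c(OC)c(OC)c(O)cc1[C@H]1COc2cc(OC)c(OC)cc2C1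
F4 | step 10 | 4-amino-5-[(3S)-6,7-dimethoxy-3,4-dihydro-2H-chromen-3-yl]-2,3-dimethoxyphenol | Nc1c(OC)c(OC)c(O)cc1[C@H]1COc2cc(OC)c(OC)cc2C1
F5 | step 5 | (3R)-3-(iodomethyl)-6,7-dimethoxy-3,4-dihydro-2H-chromene | IC[C@H]1COc2cc(OC)c(OC)cc2C1
F6 | step 5 | 1-methoxy-3-(phenylsulfinyl)propan-2-one | COCC(=O)CS(=O)c1ccccc1
F7 | step 5 | 4-[(3S)-6,7-dimethoxy-3,4-dihydro-2H-chromen-3-yl]-1-methoxy-3-(phenylsulfinyl)butan-2-one | COCC(=O)C(C[C@H]1COc2cc(OC)c(OC)cc2C1)S(=O)c1ccccc1
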